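## Retrosynthetic overview

- The core is numbered as a chromene (O1, C2, C3, C4, C4a, C5–C8, C8a). Ring A is the carbocycle and ring B the pyranone. The acid is unmasked last from its tert-butyl ester.
- Both rings are disconnected at once to an acyclic ynone and an anti-aldol hydroxy ester: O1–C8a, then C4–C4a (ring B), then C7–C8 (ring A), in one flask. The cyclobutane is carried intact from (−)-verbenone.
- Enabling feature: the ynone C5(=O)–C4a≡C8a, set between the quaternary C6 (which carries ester C7) and the propargylic C8. C8a is the only Michael terminus for O1, C4a becomes an allenolate carbon six atoms from ester C4, and C8 becomes vinylogously acidic six atoms from C7.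
- The ynone comes from a chiral malonic half-acid and a chiral alkyne by acyl Sonogashira coupling. C6 is set by phase-transfer prenylation of a mixed malonate, the benzylic centre by anhydride desymmetrisation, and C2/C3 come from methyl (R)-3-hydroxybutanoate.

Key step: step 15

Remark (tautomerism): the last two compounds are enolised β-triketones. They are drawn as the C5-enol of the target, and the route is assumed to give the same equilibrating tautomer set.

Remark (catalyst sense): in steps 7 and 9 the catalyst antipode named is the one expected to give the drawn configuration. The sense of induction for these particular substrates is not established, and the enantiomeric (step 7) or pseudo-enantiomeric (step 9) catalyst is the direct substitute if it proves reversed.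

## Route

Step 1
Reactants: 1 (1S,5S)-(−)-verbenone
Product: 2 (1S,3R)-3-acetyl-2,2-dimethylcyclobutane-1-carboxylic acid (cis-pinononic acid)
Conditions: RuCl3·xH2O (2 mol%), NaIO4 (4.2 equiv), CCl4/MeCN/H2O, 23 °C
Reagents that add atoms: sodium periodate, [Na+].[O-]I(=O)(=O)=O; water, O
Why: RuO4-type oxidative cleavage of the enone C=C gives the methyl ketone and an α-keto acid that is decarboxylated oxidatively to the acid, and the two ring stereocentres are not touched and stay cis.

Step 2
Reactants: 2 cis-pinononic acid
Product: 3 (1S,3S)-2,2-dimethyl-3-(prop-1-en-2-yl)cyclobutane-1-carboxylic acid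
Conditions: Ph3PCH3Br (2.5 equiv), KOtBu (3.5 equiv), THF, 0 to 40 °C; aq. HCl to pH 3
Reagents that add atoms: methyltriphenylphosphonium bromide, C[P+](c1ccccc1)(c1ccccc1)c1ccccc1.[Br-]
Why: Wittig methylenation of the methyl ketone on the preformed potassium carboxylate, which shields C1 from enolisation, while C3 should keep its configuration because the ketone enolises mainly toward its methyl group.

Step 3
Reactants: 3 isopropenyl acid
Product: 4 [(1S,3S)-2,2-dimethyl-3-(prop-1-en-2-yl)cyclobutyl]methanol
Conditions: LiAlH4, Et2O, 0 to 23 °C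
Reagents that add atoms: none
Why: hydride reduction of the carboxylic acid to the primary alcohol, which leaves the isolated alkene and both stereocentres alone.

Step 4
Reactants: 4 cyclobutylmethanol
Product: 5 (1S,3S)-1-(iodomethyl)-2,2-dimethyl-3-(prop-1-en-2-yl)cyclobutane
Conditions: PPh3, I2, imidazole, CH2Cl2, 0 to 23 °C, dark
Reagents that add atoms: iodine, II
Why: Appel-type iodination through the alkoxyphosphonium salt is an SN2 displacement at the primary carbon, so no cyclobutylcarbinyl cation and no ring expansion is involved.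

Step 5
Reactants: 6 3-tert-butoxy-3-oxopropanoic acid (mono-tert-butyl malonate); 7 2,2-diphenylethanol
Product: 8 tert-butyl 2,2-diphenylethyl malonate
Conditions: DCC, DMAP (5 mol%), CH2Cl2, 0 to 23 °C
Reagents that add atoms: none
Why: Steglich esterification gives the mixed malonate whose two unlike esters are what the chiral catalyst of step 7 differentiates.

Step 6
Reactants: 8 mixed malonate (1.5 equiv); 5 iodide
Product: 9 tert-butyl 2,2-diphenylethyl 2-{[(1R,3S)-2,2-dimethyl-3-(prop-1-en-2-yl)cyclobutyl]methyl}malonate (both epimers at the malonate carbon)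
Conditions: NaH, DMF, 0 to 60 °C
Reagents that add atoms: none
Why: malonic ester alkylation by SN2 at the primary iodide, where the new malonate CH is a transient stereocentre that is erased on enolisation in step 7.

Step 7
Reactants: 9 monoalkyl malonate
Product: 10 1-tert-butyl 3-(2,2-diphenylethyl) (2S)-2-{[(1R,3S)-2,2-dimethyl-3-(prop-1-en-2-yl)cyclobutyl]methyl}-2-(3-methylbut-2-en-1-yl)propanedioate
Conditions: prenyl bromide (5 equiv), (11bR,11'bR)-2,6-bis(3,4,5-trifluorophenyl)-3,3',5,5'-tetrahydro-4,4'-spirobi[dinaphtho[2,1-c:1',2'-e]azepin]-4-ium bromide (5 mol%), 50% aq. KOH, toluene, −40 °C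
Reagents that add atoms: 1-bromo-3-methylbut-2-ene, CC(C)=CCBr
Why: enantioselective phase-transfer alkylation of an α-monosubstituted tert-butyl 2,2-diphenylethyl malonate, in which the chiral N-spiro ammonium cation pairs with the enolate and exposes one face by telling the two unlike esters apart, so the quaternary C6 should be set as (2S) under catalyst control.

Step 8
Reactants: 10 quaternary malonate
Product: 11 (2R)-2-{[(1R,3S)-2,2-dimethyl-3-(prop-1-en-2-yl)cyclobutyl]methyl}-3-(2,2-diphenylethoxy)-2-(3-methylbut-2-en-1-yl)-3-oxopropanoic acid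
Conditions: Me3SiOTf (2.5 equiv), 2,6-lutidine (4 equiv), CH2Cl2, 0 to 23 °C; aq. citric acid
Reagents that add atoms: none
Why: silyl-triflate-mediated cleavage of the tert-butyl ester (O-silylation, loss of isobutene, hydrolysis of the silyl ester) under lutidine buffering should spare the prenyl and isopropenylcyclobutane groups that a protic acid would endanger, and the primary ester and C6 are unaffected.

Step 9
Reactants: 12 3-phenylglutaric anhydride (4-phenyloxane-2,6-dione)
Product: 13 (3R)-5-methoxy-5-oxo-3-phenylpentanoic acid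
Conditions: MeOH (10 equiv), hydroquinine anthraquinone-1,4-diyl diether (DHQ)2AQN (10 mol%), Et2O, −40 °C
Reagents that add atoms: methanol, CO
Why: alkaloid-catalysed enantioselective methanolysis (desymmetrisation) of the prochiral anhydride, in which the quinuclidine acts as general base and differentiates the two enantiotopic carbonyls, sets the benzylic centre.

Step 10
Reactants: 13 hemiester
Product: 14 1-tert-butyl 5-methyl (3S)-3-phenylpentanedioate
Conditions: tert-butyl 2,2,2-trichloroacetimidate, BF3·OEt2 (2 mol%), cyclohexane/CH2Cl2, 23 °C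
Reagents that add atoms: tert-butyl 2,2,2-trichloroacetimidate, CC(C)(C)OC(=N)C(Cl)(Cl)Cl
Why: acid-catalysed tert-butylation of the carboxylic acid by the imidate gives the non-electrophilic ester needed for step 15 without touching the stereocentre.

Step 11
Reactants: 14 mixed diester
Product: 15 tert-butyl (3S)-5-oxo-3-phenylpentanoate
Conditions: iBu2AlH (1.05 equiv), CH2Cl2, −78 °C; aq. Rochelle salt
Reagents that add atoms: none
Why: partial reduction of the methyl ester through the aluminium hemiacetal that is stable at −78 °C, with the tert-butyl ester much less reactive.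

Step 12
Reactants: 15 aldehyde
Product: 16 tert-butyl (3S)-3-phenylhex-5-ynoate
Conditions: dimethyl (1-diazo-2-oxopropyl)phosphonate, K2CO3, MeOH, 0 to 23 °C
Reagents that add atoms: dimethyl (1-diazo-2-oxopropyl)phosphonate, COP(=O)(OC)C(=[N+]=[N-])C(C)=O
Why: Seyferth–Gilbert homologation with the Ohira–Bestmann reagent converts the aldehyde into the terminal alkyne under conditions that leave the tert-butyl ester and the non-acidic benzylic centre intact.

Step 13
Reactants: 11 malonic half-acid; 16 alkyne
Product: 18 9-tert-butyl 1-(2,2-diphenylethyl) (2R,7S)-2-{[(1R,3S)-2,2-dimethyl-3-(prop-1-en-2-yl)cyclobutyl]methyl}-2-(3-methylbut-2-en-1-yl)-3-oxo-7-phenylnon-4-ynedioate, via acid chloride 17 (not isolated)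
Conditions: 1-chloro-N,N,2-trimethylprop-1-en-1-amine, CH2Cl2, 0 to 23 °C; then 16, PdCl2(PPh3)2 (2 mol%), CuI (4 mol%), Et3N, THF, 23 °C
Reagents that add atoms: none
Why: the α-chloroenamine makes the acid chloride without free HCl (no α-hydrogen, so no ketene), and acyl Sonogashira coupling (oxidative addition to zerovalent palladium, transmetalation from the copper acetylide, reductive elimination) gives the ynone while tolerating both esters.

Step 14
Reactants: 19 methyl (3R)-3-hydroxybutanoate
Product: 20 methyl (2R,3R)-3-hydroxy-2-methylbutanoate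
Conditions: LiN(iPr)2 (2.2 equiv), THF, −78 to −20 °C; MeI, DMPU, −78 to 0 °C; aq. HCl
Reagents that add atoms: iodomethane, CI
Why: Fráter–Seebach alkylation, in which the chelated alkoxide-enolate dianion is methylated anti to the carbinol methyl group and so gives the anti (2R,3R) ester.

Step 15
Reactants: 18 ynone; 20 anti-aldol ester (1.1 equiv)
Product: 23 tert-butyl (3S)-3-[(2R,3R,6R)-6-{[(1R,3S)-2,2-dimethyl-3-(prop-1-en-2-yl)cyclobutyl]methyl}-5-hydroxy-2,3-dimethyl-6-(3-methylbut-2-en-1-yl)-4,7-dioxo-3,4,6,7-tetrahydro-2H-chromen-8-yl]-3-phenylpropanoate, via sodium allenolate 21 (not isolated), via dihydropyranone 22 (not isolated)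
Conditions: 20, NaH (1.05 equiv), THF, −20 °C; then 18, −40 to 23 °C; AcOH quench
Reagents that add atoms: none
Why: Proposed new method: the sodium alkoxide of 20 adds 1,4 to the ynone at C8a (O1–C8a), the allenolate carbon C4a attacks the methyl ester C4 six atoms away (C4–C4a, loss of methoxide) to give dihydropyranone 22, and the methoxide then removes the now vinylogously acidic C8–H so that C8 attacks ester C7 (vinylogous Dieckmann, loss of 2,2-diphenylethoxide), with the enolate of the resulting β-triketone as thermodynamic sink. The closest known reaction types are the oxa-Michael/Dieckmann annulation of hydroxy esters with acrylates or alkynoates, Michael–Claisen annulations of the Staunton–Weinreb kind, and the Dieckmann closure of 3,5-dioxo esters to 2,2-dialkylcyclohexane-1,3,5-triones; their merger on an ynone so that both rings form at once is the new element. Ring B closes 6-exo-trig at the C4 ester carbonyl with C4a=C8a endocyclic, and ring A closes 6-exo-trig at the C7 ester, the cis placement of C5 and C8 on C4a=C8a that this needs being enforced by ring B. No stereocentre is created: C2, C6, the benzylic centre and the cyclobutane centres are carried in unchanged, and C3 (α to C4=O) can only equilibrate to the trans-diequatorial (2R,3R) arrangement already present. The step needs 1,4- over 1,2-addition (the C5 carbonyl is neopentyl-type, next to quaternary C6), acylation of C4a by the methyl ester only (the side-chain ester is tert-butyl and C7 cannot be reached from C4a without a four-membered ring), and Claisen closure faster than β-elimination of the alkoxy ester (stoichiometric preformed alkoxide, aprotic medium, no free base present before ring B has closed). If the allenolate is protonated, or the ynone first isomerises to the allenone, γ-deprotonation or alkoxide addition gives the same dienolate, which is acylated at C4a and converges on 22.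

Step 16
Reactants: 23 tert-butyl ester
Product: 24 (3S)-3-[(2R,3R,6R)-6-{[(1R,3S)-2,2-dimethyl-3-(prop-1-en-2-yl)cyclobutyl]methyl}-5-hydroxy-2,3-dimethyl-6-(3-methylbut-2-en-1-yl)-4,7-dioxo-3,4,6,7-tetrahydro-2H-chromen-8-yl]-3-phenylpropanoic acid (target)
Conditions: Me3SiOTf (4 equiv), 2,6-lutidine (6 equiv), CH2Cl2, 0 °C; pH 5 buffer
Reagents that add atoms: none
Why: buffered silyl-triflate cleavage of the tert-butyl ester (transient silyl enol ether and silyl ester are hydrolysed on work-up) avoids the protic acid that would cyclise the C5 enol onto the prenyl group or open the isopropenylcyclobutane, and leaves all six stereocentres in place.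

## Compound list

1 | (1S,5S)-(−)-verbenone | CC1=CC(=O)[C@H]2C[C@@H]1C2(C)C | starting material
2 | (1S,3R)-3-acetyl-2,2-dimethylcyclobutane-1-carboxylic acid | CC(=O)[C@@H]1C[C@H](C(=O)O)C1(C)C | intermediate
3 | (1S,3S)-2,2-dimethyl-3-(prop-1-en-2-yl)cyclobutane-1-carboxylic acid | C=C(C)[C@@H]1C[C@H](C(=O)O)C1(C)C | intermediate
4 | [(1S,3S)-2,2-dimethyl-3-(prop-1-en-2-yl)cyclobutyl]methanol | C=C(C)[C@@H]1C[C@H](CO)C1(C)C | intermediate
5 | (1S,3S)-1-(iodomethyl)-2,2-dimethyl-3-(prop-1-en-2-yl)cyclobutane | C=C(C)[C@@H]1C[C@H](CI)C1(C)C | intermediate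
6 | 3-tert-butoxy-3-oxopropanoic acid | CC(C)(C)OC(=O)CC(=O)O | starting material
7 | 2,2-diphenylethanol | OCC(c1ccccc1)c1ccccc1 | starting material
8 | tert-butyl 2,2-diphenylethyl malonate | CC(C)(C)OC(=O)CC(=O)OCC(c1ccccc1)c1ccccc1 | intermediate
9 | tert-butyl 2,2-diphenylethyl 2-{[(1R,3S)-2,2-dimethyl-3-(prop-1-en-2-yl)cyclobutyl]methyl}malonate, epimers at the malonate carbon | C=C(C)[C@@H]1C[C@H](CC(C(=O)OC(C)(C)C)C(=O)OCC(c2ccccc2)c2ccccc2)C1(C)C | intermediate
10 | (2S)-quaternary tert-butyl 2,2-diphenylethyl malonate carrying the cyclobutylmethyl and prenyl groups | C=C(C)[C@@H]1C[C@H](C[C@@](C(=O)OC(C)(C)C)(CC=C(C)C)C(=O)OCC(c2ccccc2)c2ccccc2)C1(C)C | intermediate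
11 | (2R)-malonic half-acid, 2,2-diphenylethyl ester retained | C=C(C)[C@@H]1C[C@H](C[C@@](C(=O)O)(CC=C(C)C)C(=O)OCC(c2ccccc2)c2ccccc2)C1(C)C | intermediate
12 | 3-phenylglutaric anhydride | O=C1CC(c2ccccc2)CC(=O)O1 | starting material
13 | (3R)-5-methoxy-5-oxo-3-phenylpentanoic acid | COC(=O)C[C@@H](CC(=O)O)c1ccccc1 | intermediate
14 | 1-tert-butyl 5-methyl (3S)-3-phenylpentanedioate | COC(=O)C[C@@H](CC(=O)OC(C)(C)C)c1ccccc1 | intermediate
15 | tert-butyl (3S)-5-oxo-3-phenylpentanoate | O=CC[C@@H](CC(=O)OC(C)(C)C)c1ccccc1 | intermediate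
16 | tert-butyl (3S)-3-phenylhex-5-ynoate | C#CC[C@@H](CC(=O)OC(C)(C)C)c1ccccc1 | intermediate
17 | 2,2-diphenylethyl (2S)-3-chloro-2-{[(1R,3S)-2,2-dimethyl-3-(prop-1-en-2-yl)cyclobutyl]methyl}-2-(3-methylbut-2-en-1-yl)-3-oxopropanoate (acid chloride of 11) | C=C(C)[C@@H]1C[C@H](C[C@@](C(Cl)=O)(CC=C(C)C)C(=O)OCC(c2ccccc2)c2ccccc2)C1(C)C | intermediate
18 | ynone: 9-tert-butyl 1-(2,2-diphenylethyl) (2R,7S)-2-(cyclobutylmethyl)-2-prenyl-3-oxo-7-phenylnon-4-ynedioate as named in step 13 | C=C(C)[C@@H]1C[C@H](C[C@@](C(=O)C#CC[C@@H](CC(=O)OC(C)(C)C)c2ccccc2)(CC=C(C)C)C(=O)OCC(c2ccccc2)c2ccccc2)C1(C)C | intermediate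
19 | methyl (3R)-3-hydroxybutanoate | C[C@@H](O)CC(=O)OC | starting material
20 | methyl (2R,3R)-3-hydroxy-2-methylbutanoate | C[C@@H](O)[C@@H](C)C(=O)OC | intermediate
21 | sodium allenolate formed by addition of the alkoxide of 20 to C8a of 18 | C=C(C)[C@@H]1C[C@H](C[C@@](C([O-])=C=C(O[C@H](C)[C@@H](C)C(=O)OC)C[C@@H](CC(=O)OC(C)(C)C)c2ccccc2)(CC=C(C)C)C(=O)OCC(c2ccccc2)c2ccccc2)C1(C)C.[Na+] | intermediate
22 | (2R,3R)-2,3-dimethyl-2,3-dihydro-4H-pyran-4-one carrying at C5 the keto-malonate chain (C5, C6, ester C7) and at C6 the (2S)-4-tert-butoxy-4-oxo-2-phenylbutyl chain | C=C(C)[C@@H]1C[C@H](C[C@@](C(=O)C2=C(C[C@@H](CC(=O)OC(C)(C)C)c3ccccc3)O[C@H](C)[C@@H](C)C2=O)(CC=C(C)C)C(=O)OCC(c2ccccc2)c2ccccc2)C1(C)C | intermediate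
23 | tert-butyl ester of the target, as named in step 15 | C=C(C)[C@@H]1C[C@H](C[C@@]2(CC=C(C)C)C(=O)C([C@@H](CC(=O)OC(C)(C)C)c3ccccc3)=C3O[C@H](C)[C@@H](C)C(=O)C3=C2O)C1(C)C | intermediate
24 | target acid, as named in step 16 | C=C(C)[C@@H]1C[C@H](C[C@@]2(CC=C(C)C)C(=O)C([C@@H](CC(=O)O)c3ccccc3)=C3O[C@H](C)[C@@H](C)C(=O)C3=C2O)C1(C)C | target

## Step count and risks

Total step count: 16. Longest linear sequence: 10 steps (1, 2, 3, 4, 6, 7, 8, 13, 15, 16).

**1. Step 15 (Proposed new method).** What may go wrong:
- β-elimination of the β-alkoxy ester (loss of the C2–C3 unit as a tiglate) before the Claisen closure;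
- 1,2-attack of the alkoxide at C5 followed by retro-Claisen cleavage at C6;
- slow Dieckmann closure at the hindered C7 ester;
- erosion of the C2 configuration by reversible retro-oxa-Michael opening of ring B.

Fallback, from 18, re-entering at 22 and then 23: pyrrolidine (EtOH, 23 °C) adds to the ynone to give the enaminone F1, which aqueous oxalic acid in THF hydrolyses to the 1,3-diketone F2. In parallel 20 is silylated (tBuMe2SiCl, imidazole, DMF) to the silyl ether F3, saponified (LiOH, THF/H2O) to the acid F4 and converted with oxalyl chloride and catalytic DMF into the acid chloride F5. Soft enolisation of F2 (MgBr2·OEt2, iPr2NEt, CH2Cl2) and C-acylation at C4a with F5 gives the triketone F6. HF·pyridine in THF removes the silyl group, and the δ-hydroxy triketone should cyclodehydrate at the unhindered C8a carbonyl (C5 is neopentyl-type) to the dihydropyranone 22, now isolated. NaOMe in THF/MeOH then closes ring A by Dieckmann condensation to 23. Each operation is of a known type: amine addition to ynones, magnesium-mediated C-acylation of β-diketones, acid cyclodehydration of δ-hydroxy-β-diketones to dihydropyranones, and Dieckmann closure of 3,5-dioxo esters.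

**2. Step 7.** What may go wrong: poor facial discrimination of the fully substituted enolate ion pair, because the α-substituent is large and itself chiral (possible mismatch with the catalyst), together with slow alkylation at −40 °C.

Fallback, from 9, returning at 11: non-selective prenylation (NaH, prenyl bromide, THF) gives the C2-epimeric diester mixture F7, and Me3SiOTf/2,6-lutidine converts it into the epimeric half-acids F8. Because the cyclobutane is enantiopure these are diastereomers. The (2R) acid is separated by fractional crystallisation of its salt F9 with the 1-phenylethylamine enantiomer that delivers this epimer (or by preparative chromatography) and liberated with dilute acid as 11. This replaces catalyst control by separation.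

**3. Step 6.** What may go wrong: slow SN2 displacement and competing E2 elimination at the β-branched iodide that sits next to the gem-dimethyl carbon, with a bulky malonate anion.

Fallback, from 4, returning at 9: Dess–Martin oxidation gives the aldehyde F10. Three-component reductive alkylation with 2,2-dimethyl-1,3-dioxane-4,6-dione and Hantzsch ester (L-proline, EtOH, 23 °C; Knoevenagel condensation then transfer hydrogenation) gives the alkyl Meldrum's acid F11. Heating with 7 in toluene at 90 °C opens it to the half-ester F12, and tert-butylation (tert-butyl 2,2,2-trichloroacetimidate, catalytic BF3·OEt2) gives 9. The C–C bond is thus made by condensation and reduction, not by substitution.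

## Further compounds

F1 | step 15 | pyrrolidine enaminone of 18 (amine on C8a) | C=C(C)[C@@H]1C[C@H](C[C@@](C(=O)C=C(C[C@@H](CC(=O)OC(C)(C)C)c2ccccc2)N2CCCC2)(CC=C(C)C)C(=O)OCC(c2ccccc2)c2ccccc2)C1(C)C
F2 | step 15 | 1,3-diketone (C5 and C8a carbonyls) derived from 18 | C=C(C)[C@@H]1C[C@H](C[C@@](C(=O)CC(=O)C[C@@H](CC(=O)OC(C)(C)C)c2ccccc2)(CC=C(C)C)C(=O)OCC(c2ccccc2)c2ccccc2)C1(C)C
F3 | step 15 | methyl (2R,3R)-3-[(tert-butyldimethylsilyl)oxy]-2-methylbutanoate | C[C@@H](O[Si](C)(C)C(C)(C)C)[C@@H](C)C(=O)OC
F4 | step 15 | (2R,3R)-3-[(tert-butyldimethylsilyl)oxy]-2-methylbutanoic acid | C[C@@H](O[Si](C)(C)C(C)(C)C)[C@@H](C)C(=O)O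
F5 | step 15 | (2R,3R)-3-[(tert-butyldimethylsilyl)oxy]-2-methylbutanoyl chloride | C[C@@H](O[Si](C)(C)C(C)(C)C)[C@@H](C)C(Cl)=O
F6 | step 15 | triketone: F2 acylated at C4a by the silyloxy acyl group | C=C(C)[C@@H]1C[C@H](C[C@@](C(=O)C(C(=O)[C@H](C)[C@@H](C)O[Si](C)(C)C(C)(C)C)C(=O)C[C@@H](CC(=O)OC(C)(C)C)c2ccccc2)(CC=C(C)C)C(=O)OCC(c2ccccc2)c2ccccc2)C1(C)C
F7 | step 7 | C2-epimeric mixture of diester 10 | C=C(C)[C@@H]1C[C@H](CC(C(=O)OC(C)(C)C)(CC=C(C)C)C(=O)OCC(c2ccccc2)c2ccccc2)C1(C)C
F8 | step 7 | C2-epimeric mixture of half-acid 11 | C=C(C)[C@@H]1C[C@H](CC(C(=O)O)(CC=C(C)C)C(=O)OCC(c2ccccc2)c2ccccc2)C1(C)C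
F9 | step 7 | 1-phenylethylammonium salt of 11 (the single amine enantiomer is drawn without its configuration) | C=C(C)[C@@H]1C[C@H](C[C@@](C(=O)[O-])(CC=C(C)C)C(=O)OCC(c2ccccc2)c2ccccc2)C1(C)C.CC([NH3+])c1ccccc1
F10 | step 6 | (1S,3S)-2,2-dimethyl-3-(prop-1-en-2-yl)cyclobutane-1-carbaldehyde | C=C(C)[C@@H]1C[C@H](C=O)C1(C)C
F11 | step 6 | 5-{[(1R,3S)-2,2-dimethyl-3-(prop-1-en-2-yl)cyclobutyl]methyl}-2,2-dimethyl-1,3-dioxane-4,6-dione | C=C(C)[C@@H]1C[C@H](CC2C(=O)OC(C)(C)OC2=O)C1(C)C
F12 | step 6 | 2-{[(1R,3S)-2,2-dimethyl-3-(prop-1-en-2-yl)cyclobutyl]methyl}-3-(2,2-diphenylethoxy)-3-oxopropanoic acid | C=C(C)[C@@H]1C[C@H](CC(C(=O)O)C(=O)OCC(c2ccccc2)c2ccccc2)C1(C)C
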